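**Plan**
- **Retrosynthetic cuts.** After removal of two MOM groups, the pyranone ring (O1, C2, C3, C4, C4a, C8a) is contracted: bond C3–C4 is cut and C2–C4 is remade. This leads back to a 2-aryl-2-(iodomethyl)benzofuran-3(2H)-one.
- **Enabling feature.** C2 carries both the ring oxygen O1 and the 4-oxyphenyl ring, and it lies 1,3 to the C4 ketone. A radical at C2 is therefore tertiary, benzylic and α-oxygenated, which makes it the sink of a radical 1,2-acyl shift.
- **Further cuts.** These are C2–CH2I (enolate alkylation), O1–C2 (closure of a benzoin), the two aryl–prenyl bonds and the aryl–acyl bond. The last intermediate is a deoxybenzoin with a symmetric ring A, an isoflavonoid-type skeleton that is easier to build than the flavanone.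
- **Forward order.** Ring A is acylated, diprenylated and O-methylated. The five-membered furanone closes first, and the six-membered ring then arises from it by one-carbon ring expansion.
- **Stereochemistry.** Everything up to the iodide is racemic. The ring expansion erases the quaternary centre, and a chiral thiol reduces the planar C2 radical (enantioconvergent). The base-labile C2 centre afterwards sees only one mild acidic step.

Key step: step 8

Assumption: the sense of induction of the peptide thiol in step 8 cannot be derived from first principles. The catalyst can be made from L- or D-cysteine, and the antipode that delivers hydrogen to the Re face of C2 (2S) is the one meant.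

Step 1
Reactants: 1 phloroglucinol; 2 4-hydroxyphenylacetic acid
Product: 3 2-(4-hydroxyphenyl)-1-(2,4,6-trihydroxyphenyl)ethan-1-one
Conditions: BF3·OEt2 (neat), 85 °C; then aq. NaOAc
Reagents that add atoms: none
Why: Friedel–Crafts (Nencki-type) C-acylation of the very electron-rich, threefold symmetric arene by the BF3-activated acid should stop after one acylation because the chelated aryl ketone is deactivated; no stereocentre is formed.

Step 2
Reactants: 3 2-(4-hydroxyphenyl)-1-(2,4,6-trihydroxyphenyl)ethan-1-one
Product: 4 2-(4-hydroxyphenyl)-1-[2,4,6-trihydroxy-3,5-bis(3-methylbut-2-en-1-yl)phenyl]ethan-1-one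
Conditions: prenyl bromide (2.1 equiv), KOH (2.1 equiv), H2O/MeOH, 0 °C to rt
Reagents that add atoms: prenyl bromide (1-bromo-3-methylbut-2-ene), CC(C)=CCBr
Why: C-alkylation of the ambident acylphloroglucinol phenolate in protic medium (hydrogen bonding to oxygen suppresses O-alkylation) occurs at the only two free ring positions, and the limited base is consumed by the far more acidic ring A hydroxyls so that the 4'-OH stays protonated.

Step 3
Reactants: 4 2-(4-hydroxyphenyl)-1-[2,4,6-trihydroxy-3,5-bis(3-methylbut-2-en-1-yl)phenyl]ethan-1-one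
Product: 5 1-[2,6-dihydroxy-4-methoxy-3,5-bis(3-methylbut-2-en-1-yl)phenyl]-2-(4-hydroxyphenyl)ethan-1-one
Conditions: TMSCHN2 (1.05 equiv), i-Pr2NEt, MeCN/MeOH 9:1, 0 °C to rt
Reagents that add atoms: (trimethylsilyl)diazomethane, C[Si](C)(C)C=[N+]=[N-]
Why: O-methylation by a diazoalkane starts with proton transfer from the most acidic OH, here the non-chelated 4-OH para to the acyl group (a vinylogous acid), so it should be methylated ahead of the chelated 2/6-OH and the ordinary phenol at C4'.

Step 4
Reactants: 5 1-[2,6-dihydroxy-4-methoxy-3,5-bis(3-methylbut-2-en-1-yl)phenyl]-2-(4-hydroxyphenyl)ethan-1-one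
Product: 6 1-[2-hydroxy-4-methoxy-6-(methoxymethoxy)-3,5-bis(3-methylbut-2-en-1-yl)phenyl]-2-[4-(methoxymethoxy)phenyl]ethan-1-one
Conditions: MOMCl (2.3 equiv), i-Pr2NEt, CH2Cl2, 0 °C to rt
Reagents that add atoms: chloromethyl methyl ether, COCCl
Why: O-alkylation with MOMCl protects the 4'-OH and one of the two equivalent ortho hydroxyls (no regiochemical issue) and should stop there because the last OH is locked in a strong hydrogen bond to the ketone and flanked by a prenyl group.

Step 5
Reactants: 6 1-[2-hydroxy-4-methoxy-6-(methoxymethoxy)-3,5-bis(3-methylbut-2-en-1-yl)phenyl]-2-[4-(methoxymethoxy)phenyl]ethan-1-one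
Product: 7 rac-2-hydroxy-1-[2-hydroxy-4-methoxy-6-(methoxymethoxy)-3,5-bis(3-methylbut-2-en-1-yl)phenyl]-2-[4-(methoxymethoxy)phenyl]ethan-1-one
Conditions: KHMDS (2.3 equiv), THF, −78 °C; 2-(phenylsulfonyl)-3-phenyloxaziridine (1.2 equiv); AcOH quench
Reagents that add atoms: 2-(phenylsulfonyl)-3-phenyloxaziridine, O=S(=O)(c1ccccc1)N1OC1c1ccccc1
Why: Davis oxidation, in which the benzylic enolate carbon of the phenoxide/enolate dianion attacks the oxaziridine oxygen while the neutral trisubstituted alkenes are inert at −78 °C; the carbinol centre forms as a racemate, which is of no consequence.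

Step 6
Reactants: 7 rac-2-hydroxy-1-[2-hydroxy-4-methoxy-6-(methoxymethoxy)-3,5-bis(3-methylbut-2-en-1-yl)phenyl]-2-[4-(methoxymethoxy)phenyl]ethan-1-one
Product: 8 rac-6-methoxy-4-(methoxymethoxy)-2-[4-(methoxymethoxy)phenyl]-5,7-bis(3-methylbut-2-en-1-yl)benzofuran-3(2H)-one
Conditions: MsCl (1.05 equiv), Et3N (2.2 equiv), CH2Cl2, −20 °C to rt, argon; used at once
Reagents that add atoms: none
Why: Mesylation of the alcohol followed in the same flask by intramolecular Williamson etherification (5-exo-tet attack of the ortho phenoxide on the α-keto benzylic sulfonate) is the classical coumaranone closure and spares MOM and prenyl groups; C2 is racemic and enolisable.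

Step 7
Reactants: 8 rac-6-methoxy-4-(methoxymethoxy)-2-[4-(methoxymethoxy)phenyl]-5,7-bis(3-methylbut-2-en-1-yl)benzofuran-3(2H)-one
Product: 9 rac-2-(iodomethyl)-6-methoxy-4-(methoxymethoxy)-2-[4-(methoxymethoxy)phenyl]-5,7-bis(3-methylbut-2-en-1-yl)benzofuran-3(2H)-one
Conditions: NaH (1.1 equiv), THF/DMPU, 0 °C; CH2I2 (8 equiv), rt to 40 °C, argon
Reagents that add atoms: diiodomethane, ICI
Why: Alkylation of the soft sodium enolate with the soft electrophile CH2I2 (in excess, so that two enolates are not bridged) should take place at carbon, as in the standard preparation of Dowd–Beckwith substrates, and gives the quaternary C2 as a racemate.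

Step 8
Reactants: 9 rac-2-(iodomethyl)-6-methoxy-4-(methoxymethoxy)-2-[4-(methoxymethoxy)phenyl]-5,7-bis(3-methylbut-2-en-1-yl)benzofuran-3(2H)-one
Product: 13 (2S)-7-methoxy-5-(methoxymethoxy)-2-[4-(methoxymethoxy)phenyl]-6,8-bis(3-methylbut-2-en-1-yl)chroman-4-one, via primary alkyl radical 10 (not isolated), via cyclopropyloxyl radical 11 (not isolated), via C2 benzylic radical 12 (not isolated)
Conditions: (TMS)3SiH (1.5 equiv, syringe pump), cysteine-based β-turn peptide thiol (5 mol %), V-70 (20 mol %, in portions), degassed PhMe (0.02 M), 30 °C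
Reagents that add atoms: none
Why: Proposed new method: (TMS)3Si• abstracts iodine from rac-9; the primary radical 10 adds to the neighbouring C3 ketone carbon (3-exo-trig, transient cyclopropane), and the cyclopropyloxyl radical 11 breaks the ring-fusion bond C2–C3, so that the ketone returns and the five-membered furanone becomes the six-membered pyranone by a net 1,2-acyl shift, the six-membered ring arising by bond cleavage inside the bicyclo[3.1.0] unit and not by a direct closure. The closest known reaction types are the Dowd–Beckwith one-carbon ring expansion of α-(halomethyl) cyclic ketones and thiol polarity-reversal catalysis with a chiral thiol as hydrogen-atom donor; their union, and an O,aryl-substituted instead of an ester-substituted migration origin, has not been shown on benzofuran-3(2H)-ones. Of the three bonds at the oxyl-bearing carbon of 11 only C2–C3 releases a radical (12) that is tertiary, benzylic to the 4-oxyphenyl ring and α to O1, which should make the expansion regioselective and practically irreversible. The quaternary centre of 9 is erased in planar 12, so both enantiomers converge, and the single stereocentre C2 is set when nucleophilic 12 takes hydrogen on its Re face from the electrophilic S–H of the peptide thiol, which is expected to dock by hydrogen bonds on the C4 ketone (free of chelation because O5 is MOM-protected). The acyl shift has to outrun direct reduction of 10, the intrinsically much slower 1,2-aryl (neophyl) shift and β-scission of C2–O1, which is why both hydrogen donors are kept very dilute and the mixture is held at 30 °C rather than cooled. Stabilised 12 should react only sluggishly with Si–H, so the chiral thiol should be the effective donor, and the silane should intercept thiyl radicals before they re-abstract H-2 of 13 or add to the prenyl groups.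

Step 9
Reactants: 13 (2S)-7-methoxy-5-(methoxymethoxy)-2-[4-(methoxymethoxy)phenyl]-6,8-bis(3-methylbut-2-en-1-yl)chroman-4-one
Product: 14 (2S)-5-hydroxy-2-(4-hydroxyphenyl)-7-methoxy-6,8-bis(3-methylbut-2-en-1-yl)chroman-4-one
Conditions: aq. HCl (3 M)/MeOH, 40 °C
Reagents that add atoms: none
Why: Acid-catalysed acetal exchange with MeOH removes both MOM groups; base, which would open the ring by retro-oxa-Michael reaction and racemise C2, is avoided, and the mild acid should leave the prenyl groups uncyclised.

**Compound list**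
1 | phloroglucinol | Oc1cc(O)cc(O)c1 | starting material
2 | 4-hydroxyphenylacetic acid | OC(=O)Cc1ccc(O)cc1 | starting material
3 | 2-(4-hydroxyphenyl)-1-(2,4,6-trihydroxyphenyl)ethan-1-one | O=C(Cc1ccc(O)cc1)c1c(O)cc(O)cc1O | intermediate
4 | 2-(4-hydroxyphenyl)-1-[2,4,6-trihydroxy-3,5-bis(3-methylbut-2-en-1-yl)phenyl]ethan-1-one | O=C(Cc1ccc(O)cc1)c1c(O)c(CC=C(C)C)c(O)c(CC=C(C)C)c1O | intermediate
5 | 1-[2,6-dihydroxy-4-methoxy-3,5-bis(3-methylbut-2-en-1-yl)phenyl]-2-(4-hydroxyphenyl)ethan-1-one | O=C(Cc1ccc(O)cc1)c1c(O)c(CC=C(C)C)c(OC)c(CC=C(C)C)c1O | intermediate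
6 | 1-[2-hydroxy-4-methoxy-6-(methoxymethoxy)-3,5-bis(3-methylbut-2-en-1-yl)phenyl]-2-[4-(methoxymethoxy)phenyl]ethan-1-one | O=C(Cc1ccc(OCOC)cc1)c1c(O)c(CC=C(C)C)c(OC)c(CC=C(C)C)c1OCOC | intermediate
7 | rac-2-hydroxy-1-[2-hydroxy-4-methoxy-6-(methoxymethoxy)-3,5-bis(3-methylbut-2-en-1-yl)phenyl]-2-[4-(methoxymethoxy)phenyl]ethan-1-one | O=C(C(O)c1ccc(OCOC)cc1)c1c(O)c(CC=C(C)C)c(OC)c(CC=C(C)C)c1OCOC | intermediate
8 | rac-6-methoxy-4-(methoxymethoxy)-2-[4-(methoxymethoxy)phenyl]-5,7-bis(3-methylbut-2-en-1-yl)benzofuran-3(2H)-one (in equilibrium with its 3-hydroxybenzofuran tautomer) | O=C1C(c2ccc(OCOC)cc2)Oc2c(CC=C(C)C)c(OC)c(CC=C(C)C)c(OCOC)c21 | intermediate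
9 | rac-2-(iodomethyl)-6-methoxy-4-(methoxymethoxy)-2-[4-(methoxymethoxy)phenyl]-5,7-bis(3-methylbut-2-en-1-yl)benzofuran-3(2H)-one | O=C1C(CI)(c2ccc(OCOC)cc2)Oc2c(CC=C(C)C)c(OC)c(CC=C(C)C)c(OCOC)c21 | intermediate
10 | primary alkyl radical (CH2• on C2 of the benzofuranone) | O=C1C([CH2])(c2ccc(OCOC)cc2)Oc2c(CC=C(C)C)c(OC)c(CC=C(C)C)c(OCOC)c21 | intermediate
11 | cyclopropyloxyl radical (cyclopropane fused to the C2–C3 bond of the dihydrobenzofuran, O• on the former ketone carbon) | [O]C12CC1(c1ccc(OCOC)cc1)Oc1c(CC=C(C)C)c(OC)c(CC=C(C)C)c(OCOC)c12 | intermediate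
12 | ring-expanded 4-oxochroman-2-yl radical (planar C2) | O=C1C[C](c2ccc(OCOC)cc2)Oc2c(CC=C(C)C)c(OC)c(CC=C(C)C)c(OCOC)c21 | intermediate
13 | (2S)-7-methoxy-5-(methoxymethoxy)-2-[4-(methoxymethoxy)phenyl]-6,8-bis(3-methylbut-2-en-1-yl)chroman-4-one | COc1c(CC=C(C)C)c(OCOC)c2c(c1CC=C(C)C)O[C@H](c1ccc(OCOC)cc1)CC2=O | intermediate
14 | (2S)-5-hydroxy-2-(4-hydroxyphenyl)-7-methoxy-6,8-bis(3-methylbut-2-en-1-yl)chroman-4-one | COc1c(CC=C(C)C)c(O)c2c(c1CC=C(C)C)O[C@H](c1ccc(O)cc1)CC2=O | target

Total step count: 9. Longest linear sequence: 9 steps (from 1 or 2 to 14).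

**Steps most likely to fail**

**Step 8.**
- What may go wrong before the acyl shift: hydrogen transfer to the primary radical, β-scission of the C2–O1 bond, or a hydrogen shift from the doubly activated CH2 of the neighbouring prenyl group.
- What may go wrong at C2: poor facial selectivity of the hydrogen transfer, or erosion of the enantiomeric purity by back-abstraction of H-2 through thiyl radicals.
- The fallback uses known chemistry, sets out from 9 and returns at 13.
- The ring expansion is run in the classical achiral way (Bu3SnH by syringe pump, AIBN, PhH, 80 °C). This should give the racemic bis-MOM flavanone F1.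
- F1 is then subjected to the known kinetic resolution of flavanones by asymmetric transfer hydrogenation ([Cp*RhCl((R,R)-TsDPEN)], HCO2H/Et3N, EtOAc, rt, halted near half conversion).
- The (2R) ketone is expected to be reduced to the cis-(2R,4R)-flavan-4-ol F2, and the unreacted (2S) ketone is 13.
- The alcohol can be fed back after oxidation and base-induced racemisation.

**Step 7.**
- What may go wrong: alkylation of the ambident enolate at oxygen (driven by aromatisation to the benzofuran), bridging of two enolates by one CH2 unit, and autoxidation at C2.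
- The fallback sets out from 8 and returns at 9.
- An aldol reaction with formaldehyde (aq. CH2O, cat. Et3N, THF, rt) is used, in which attack through oxygen is reversible and only C-attack persists. It should give the hydroxymethyl ketone F3.
- F3 is converted into 9 by Garegg–Samuelsson iodination (I2, PPh3, imidazole, PhMe, 70 °C).

**Step 2.**
- What may go wrong: geminal (dearomatising) over-alkylation, O-prenylation including that of the 4'-OH, and an incomplete second alkylation.
- The fallback sets out from 3 and returns at 6. It brings in the prenyl groups by cross-coupling instead of phenolate alkylation.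
- 3 is O-methylated as in step 3 to the 4-methyl ether F4 and protected as in step 4 to the bis-MOM ether F5.
- F5 is iodinated at the only two free positions of ring A (NIS, 2.1 equiv, DMF, 0 °C) to the diiodide F6.
- F6 is coupled with tributyl(3-methylbut-2-enyl)stannane under Stille conditions (Pd(PPh3)4, DMF, 90 °C) to give 6.

**Further compounds**
F1 | step 8 | rac-7-methoxy-5-(methoxymethoxy)-2-[4-(methoxymethoxy)phenyl]-6,8-bis(3-methylbut-2-en-1-yl)chroman-4-one | COc1c(CC=C(C)C)c(OCOC)c2c(c1CC=C(C)C)OC(c1ccc(OCOC)cc1)CC2=O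
F2 | step 8 | (2R,4R)-7-methoxy-5-(methoxymethoxy)-2-[4-(methoxymethoxy)phenyl]-6,8-bis(3-methylbut-2-en-1-yl)chroman-4-ol | COc1c(CC=C(C)C)c(OCOC)c2c(c1CC=C(C)C)O[C@@H](c1ccc(OCOC)cc1)C[C@H]2O
F3 | step 7 | rac-2-(hydroxymethyl)-6-methoxy-4-(methoxymethoxy)-2-[4-(methoxymethoxy)phenyl]-5,7-bis(3-methylbut-2-en-1-yl)benzofuran-3(2H)-one | O=C1C(CO)(c2ccc(OCOC)cc2)Oc2c(CC=C(C)C)c(OC)c(CC=C(C)C)c(OCOC)c21
F4 | step 2 | 1-(2,6-dihydroxy-4-methoxyphenyl)-2-(4-hydroxyphenyl)ethan-1-one | O=C(Cc1ccc(O)cc1)c1c(O)cc(OC)cc1O
F5 | step 2 | 1-[2-hydroxy-4-methoxy-6-(methoxymethoxy)phenyl]-2-[4-(methoxymethoxy)phenyl]ethan-1-one | O=C(Cc1ccc(OCOC)cc1)c1c(O)cc(OC)cc1OCOC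
F6 | step 2 | 1-[2-hydroxy-3,5-diiodo-4-methoxy-6-(methoxymethoxy)phenyl]-2-[4-(methoxymethoxy)phenyl]ethan-1-one | O=C(Cc1ccc(OCOC)cc1)c1c(O)c(I)c(OC)c(I)c1OCOC
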